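**Retrosynthetic overview**
1. Target 26 ⇐ vinyl lactone 25: the oxirane is made last by hydroxyl-directed epoxidation of the C10 vinyl group from the free 9-OH.
2. α-Methylene lactone and C7 ⇐ bridged ortho ester 18: a C7 radical cyclizes 5-exo-dig onto an alkynyl ortho ester tethered on the cis-8,9-diol; the lactone stays masked until step 16.
3. C6–O and the C7 radical precursor ⇐ iodolactonization of a C5 acetic acid chain across C6=C7; this temporary γ-lactone is later opened to carry the angelate and the acrolein unit.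
4. cis-8,9-Diol and C6=C7 ⇐ directed epoxidation and selenoxide transposition of the Diels–Alder cyclohexene.
5. Carbocycle (formed first) ⇐ catalytic enantioselective Diels–Alder reaction of a 1-silyloxybutadiene with an (E)-trisubstituted enal, setting C5, C9 and quaternary C10. Ring order: cyclohexene, temporary γ-lactone, ortho ester/lactone, oxirane.

Assumption: 3,3,3-triethoxyprop-1-yne and both antipodes of the oxazaborolidine precatalyst are taken as catalogue chemicals, and the (S)-catalyst is taken to shield the enal face as in Corey's formyl C–H···O model (its antipode would be used if the adduct proved enantiomeric).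

Convention: locants C1–C15 are those of the target's elemane skeleton (ring C5–C10; C14 = methyl on C10; C1/C2 = vinyl or oxirane carbons; C3/C4/C15 = acrolein unit; C11–C13 = lactone unit). α/β are relative to the C14 methyl, which is β.

**Route**

Step 1
Reactants: 1 crotonaldehyde, (2E)-but-2-enal
Product: 2 (1E)-1-[(tert-butyldimethylsilyl)oxy]buta-1,3-diene
Conditions: TBSOTf, Et3N, Et2O, 0 °C to rt
Reagents that add atoms: tert-butyldimethylsilyl trifluoromethanesulfonate, CC(C)(C)[Si](C)(C)OS(=O)(=O)C(F)(F)F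
Why: Silyl dienol ether formation by O-silylation of the enal and γ-deprotonation by Et3N gives the extended (E)-1-silyloxydiene.

Step 2
Reactants: 3 3-[(tert-butyldimethylsilyl)oxy]propanal; 4 2-(triphenylphosphoranylidene)propanal
Product: 5 (2E)-5-[(tert-butyldimethylsilyl)oxy]-2-methylpent-2-enal
Conditions: toluene, 80 °C
Reagents that add atoms: none
Why: Wittig olefination with the stabilised formyl ylide is E-selective and stops at the trisubstituted enal, which is less electrophilic than the aliphatic aldehyde.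

Step 3
Reactants: 2 (1E)-1-[(tert-butyldimethylsilyl)oxy]buta-1,3-diene; 5 (2E)-5-[(tert-butyldimethylsilyl)oxy]-2-methylpent-2-enal
Product: 6 (1S,2R,6S)-2-[(tert-butyldimethylsilyl)oxy]-6-{2-[(tert-butyldimethylsilyl)oxy]ethyl}-1-methylcyclohex-3-ene-1-carbaldehyde (9α-OTBS cis to CHO, C5 chain β)
Conditions: (S)-3,3-diphenyl-1-(2-methylphenyl)tetrahydro-1H,3H-pyrrolo[1,2-c][1,3,2]oxazaborole (20 mol%), HN(SO2CF3)2 (20 mol%), 2 (3 equiv), CH2Cl2, −78 to −40 °C
Reagents that add atoms: none
Why: Catalytic enantioselective Diels–Alder reaction in which the 1-silyloxy group directs "ortho" regiochemistry (C9–C10 bond), the endo boron-bound formyl group puts 9-OTBS cis to CHO, the E geometry of 5 becomes the trans relation of CHO and the C5 chain, and the catalyst blocks one enal face, so C5, C9 and quaternary C10 are set together.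

Step 4
Reactants: 6 Diels–Alder aldehyde
Product: 7 (3R,4S,5S)-3-[(tert-butyldimethylsilyl)oxy]-5-{2-[(tert-butyldimethylsilyl)oxy]ethyl}-4-ethenyl-4-methylcyclohexene
Conditions: Ph3PCH3Br, KN(SiMe3)2, THF, 0 °C to rt
Reagents that add atoms: methyltriphenylphosphonium bromide, C[P+](c1ccccc1)(c1ccccc1)c1ccccc1.[Br-]
Why: Wittig methylenation of the non-enolisable neopentyl aldehyde installs the C10 vinyl group without touching any stereocentre.

Step 5
Reactants: 7 bis-silyl ether
Product: 8 (1R,5S,6S)-6-ethenyl-5-(2-hydroxyethyl)-6-methylcyclohex-2-en-1-ol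
Conditions: Bu4NF, THF, rt to 40 °C
Reagents that add atoms: none
Why: Fluoride-mediated desilylation frees both alcohols, the allylic 9α-OH being needed as a directing group.

Step 6
Reactants: 8 diol
Product: 9 (1S,2S,3S,4R,6R)-3-ethenyl-4-(2-hydroxyethyl)-3-methyl-7-oxabicyclo[4.1.0]heptan-2-ol (7α,8α-epoxide cis to 9α-OH)
Conditions: VO(acac)2 (5 mol%), tBuOOH (1.1 equiv), CH2Cl2, 0 °C
Reagents that add atoms: tert-butyl hydroperoxide, CC(C)(C)OO
Why: Hydroxyl-directed vanadium-catalysed epoxidation delivers oxygen from the vanadate ester of the allylic 9α-OH to the same face of C7=C8 (sets C7 and C8) and is far faster for the allylic alkene than for the homoallylic vinyl group.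

Step 7
Reactants: 9 epoxy diol
Product: 12 (1S,2R,5R,6S)-6-ethenyl-5-(2-hydroxyethyl)-6-methylcyclohex-3-ene-1,2-diol (8α,9α-diol with C6=C7), via hydroxy selenide 10 (not isolated), via selenoxide 11 (not isolated)
Conditions: PhSeSePh, NaBH4, EtOH, 0 °C to reflux; then THF, 30% H2O2, pyridine, 0 °C to rt
Reagents that add atoms: none
Why: Sharpless–Lauer epoxide-to-allylic-alcohol transposition, in which PhSe− opens the epoxide trans-diaxially at C7 (remote from the hydroxyl) and the selenoxide eliminates syn away from the carbinol carbon, so the 8α-OH keeps the epoxide's configuration and the alkene moves to C6=C7.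

Step 8
Reactants: 12 triol
Product: 14 2-(6-ethenyl-4,5-dihydroxy-6-methylcyclohex-2-en-1-yl)acetic acid with the ring configuration of 12 (C5 chain β; 8α,9α-diol), via aldehyde 13 (not isolated)
Conditions: TEMPO (0.2 equiv), PhI(OAc)2 (2.5 equiv), MeCN/H2O, NaHCO3, 0 °C to rt
Reagents that add atoms: water, O
Why: Oxoammonium (TEMPO) oxidation is selective for the unhindered primary alcohol and takes it through the aldehyde hydrate to the acid while the secondary hydroxyls survive.

Step 9
Reactants: 14 dihydroxy acid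
Product: 15 4-ethenyl-5,6-dihydroxy-7-iodo-4-methylhexahydro-1-benzofuran-2(3H)-one (cis-fused 6β,3-γ-lactone; 7α-I; 8α,9α-diol; 10α-vinyl)
Conditions: I2 (2 equiv), NaHCO3 (3 equiv), MeCN/H2O, 0 °C, dark
Reagents that add atoms: iodine, II
Why: Iodolactonization in which the carboxylate on the β chain of C5 can reach C6 only from the β face (5-exo, cis-fused γ-lactone), so C6–O is set β and iodine adds anti at C7.

Step 10
Reactants: 15 iodolactone diol; 16 3,3,3-triethoxyprop-1-yne
Product: 17 8α,9α-O-(1-ethoxyprop-2-yn-1-ylidene) ortho ester of 15 (ethynyl endo under C7, ethoxy exo)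
Conditions: pyridinium p-toluenesulfonate (5 mol%), CH2Cl2, 4 Å molecular sieves, rt
Reagents that add atoms: none
Why: Acid-catalysed ortho ester exchange ties the cis-diol into a 2-alkynyl-2-ethoxy-1,3-dioxolane, ethanol adding to the dioxolanylium ion from the convex face so that the small ethynyl group sits endo (this centre, C12, is destroyed later).

Step 11
Reactants: 17 alkynyl ortho ester iodide
Product: 18 bridged ortho ester (C7α–C11 bond, exocyclic C11=C13H2, C12 carrying OEt and bonded to O8 and O9; 6β,3-lactone intact)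
Conditions: (Me3Si)3SiH (1.5 equiv, syringe pump), AIBN (0.3 equiv), toluene (0.005 M), 85 °C
Reagents that add atoms: none
Why: Proposed new method: the C7 radical from the iodide adds 5-exo-dig to the alkyne carbon held on the α face by the ortho ester, so the C7–C11 bond must form cis to O8 and the vinyl radical is reduced to the exocyclic methylene, giving the α-methylene lactone at the ortho ester oxidation level; the closest known reactions are Ueno–Stork acetal-tethered cyclizations and 5-exo-dig cyclizations of β-halo propargyl ethers, and the bridged ring is of the kind formed in the 2-(cyclopent-3-enyl)ethyl to 2-norbornyl radical cyclization.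

Step 12
Reactants: 18 bridged ortho ester lactone
Product: 19 hydroxy Weinreb amide (6β-OH; C5β-CH2C(=O)N(OMe)Me; ortho ester intact)
Conditions: MeNH(OMe)·HCl (3 equiv), iPrMgCl (6 equiv), THF, −20 to 0 °C
Reagents that add atoms: N,O-dimethylhydroxylamine hydrochloride, CNOC.Cl
Why: Weinreb aminolysis opens the only free lactone (the other is masked as the base-stable ortho ester) and frees the 6β-hydroxyl without touching C6.

Step 13
Reactants: 19 hydroxy Weinreb amide; 20 angelic acid, (2Z)-2-methylbut-2-enoic acid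
Product: 21 6β-angelate of 19
Conditions: 20, 2,4,6-Cl3C6H2COCl, Et3N, THF, 0 °C (mixed anhydride); 19, LiN(SiMe3)2, THF, −78 °C, then the anhydride, −78 to −20 °C
Reagents that add atoms: none
Why: Yamaguchi-type esterification of the lithium alkoxide with the preformed mixed anhydride at low temperature gives the angelate without Z-to-E isomerization and before the γ-hydroxy amide can relactonize.

Step 14
Reactants: 21 angelate Weinreb amide
Product: 22 aldehyde (C5β-CH2CHO; 6β-angelate; ortho ester intact)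
Conditions: iBu2AlH (1.2 equiv), THF, −78 °C; aqueous potassium sodium tartrate
Reagents that add atoms: none
Why: Hydride reduction of the Weinreb amide stops at the aldehyde through the chelated tetrahedral intermediate, and at −78 °C the hindered conjugated angelate and the ortho ester are not reduced.

Step 15
Reactants: 22 aldehyde
Product: 24 enal (C5β-C(=CH2)CHO; 6β-angelate; ortho ester intact), via Mannich base 23 (not isolated)
Conditions: CH2=NMe2+ I− (3 equiv), Et3N (5 equiv), CH2Cl2, rt
Reagents that add atoms: N,N-dimethylmethyleneiminium iodide (Eschenmoser's salt), C=[N+](C)C.[I-]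
Why: Mannich reaction followed by amine elimination (aldehyde α-methylenation) builds the 2-substituted acrolein under anhydrous basic conditions that keep the ortho ester closed, so no amine meets a free α-methylene lactone.

Step 16
Reactants: 24 ortho ester enal
Product: 25 (5R,6S,7R,8R,9S,10S)-6-angeloyloxy-9-hydroxy-3-oxoelema-1,4(15),11(13)-trien-12,8-olide (the 10-vinyl analogue of the target)
Conditions: pyridinium p-toluenesulfonate (10 mol%), THF/H2O 4:1, rt
Reagents that add atoms: water, O
Why: Ortho ester hydrolysis of the strained bridged system gives a hemiortho ester that collapses to the cis-fused five-membered 8,12-lactone, releasing the 9α-hydroxyl and ethanol.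

Step 17
Reactants: 25 vinyl lactone
Product: 26 target, (1S,5R,6S,7R,8R,9S,10S)-6-angeloyloxy-1,2-epoxy-9-hydroxy-3-oxoelema-4(15),11(13)-dien-12,8-olide
Conditions: VO(acac)2 (10 mol%), tBuOOH (1.5 equiv), CH2Cl2, 0 °C to rt
Reagents that add atoms: tert-butyl hydroperoxide, CC(C)(C)OO
Why: Hydroxyl-directed vanadium-catalysed epoxidation of the homoallylic vinyl group, the only alkene that is not electron-poor, where in the preferred chair (O9 equatorial, vinyl axial with its CH2 end pointing away from the ring) the vanadate on O9 delivers oxygen to the alkene face turned towards C9 and so gives the (1S)-oxirane.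

**Compound list**
1 | crotonaldehyde, (2E)-but-2-enal | C/C=C/C=O | starting material
2 | (1E)-1-[(tert-butyldimethylsilyl)oxy]buta-1,3-diene | C=C/C=C/O[Si](C)(C)C(C)(C)C | intermediate
3 | 3-[(tert-butyldimethylsilyl)oxy]propanal | O=CCCO[Si](C)(C)C(C)(C)C | starting material
4 | 2-(triphenylphosphoranylidene)propanal | CC(C=O)=P(c1ccccc1)(c1ccccc1)c1ccccc1 | starting material
5 | (2E)-5-[(tert-butyldimethylsilyl)oxy]-2-methylpent-2-enal | O=C/C(C)=C/CCO[Si](C)(C)C(C)(C)C | intermediate
6 | (1S,2R,6S)-2-[(tert-butyldimethylsilyl)oxy]-6-{2-[(tert-butyldimethylsilyl)oxy]ethyl}-1-methylcyclohex-3-ene-1-carbaldehyde | O=C[C@]1(C)[C@H](O[Si](C)(C)C(C)(C)C)C=CC[C@H]1CCO[Si](C)(C)C(C)(C)C | intermediate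
7 | (3R,4S,5S)-3-[(tert-butyldimethylsilyl)oxy]-5-{2-[(tert-butyldimethylsilyl)oxy]ethyl}-4-ethenyl-4-methylcyclohexene | C=C[C@]1(C)[C@H](O[Si](C)(C)C(C)(C)C)C=CC[C@H]1CCO[Si](C)(C)C(C)(C)C | intermediate
8 | (1R,5S,6S)-6-ethenyl-5-(2-hydroxyethyl)-6-methylcyclohex-2-en-1-ol | C=C[C@]1(C)[C@H](O)C=CC[C@H]1CCO | intermediate
9 | (1S,2S,3S,4R,6R)-3-ethenyl-4-(2-hydroxyethyl)-3-methyl-7-oxabicyclo[4.1.0]heptan-2-ol | C=C[C@]1(C)[C@H](O)[C@@H]2O[C@@H]2C[C@H]1CCO | intermediate
10 | hydroxy selenide: 7β-(phenylselanyl)-8α,9α-diol with 10α-vinyl and C5β-(2-hydroxyethyl) | C=C[C@]1(C)[C@H](O)[C@H](O)[C@@H]([Se]c2ccccc2)C[C@H]1CCO | intermediate (not isolated)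
11 | selenoxide of 10 (mixture at selenium) | C=C[C@]1(C)[C@H](O)[C@H](O)[C@@H]([Se](=O)c2ccccc2)C[C@H]1CCO | intermediate (not isolated)
12 | (1S,2R,5R,6S)-6-ethenyl-5-(2-hydroxyethyl)-6-methylcyclohex-3-ene-1,2-diol | C=C[C@]1(C)[C@H](O)[C@H](O)C=C[C@H]1CCO | intermediate
13 | 2-(6-ethenyl-4,5-dihydroxy-6-methylcyclohex-2-en-1-yl)acetaldehyde, ring configuration of 12 | C=C[C@]1(C)[C@H](O)[C@H](O)C=C[C@H]1CC=O | intermediate (not isolated)
14 | 2-(6-ethenyl-4,5-dihydroxy-6-methylcyclohex-2-en-1-yl)acetic acid, ring configuration of 12 | C=C[C@]1(C)[C@H](O)[C@H](O)C=C[C@H]1CC(=O)O | intermediate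
15 | 4-ethenyl-5,6-dihydroxy-7-iodo-4-methylhexahydro-1-benzofuran-2(3H)-one (6β,3-lactone, 7α-I, 8α,9α-diol, 10α-vinyl) | C=C[C@]1(C)[C@H](O)[C@H](O)[C@H](I)[C@H]2OC(=O)C[C@@H]12 | intermediate
16 | 3,3,3-triethoxyprop-1-yne (triethyl orthopropiolate) | C#CC(OCC)(OCC)OCC | starting material
17 | 8α,9α-O-(1-ethoxyprop-2-yn-1-ylidene) ortho ester of 15, ethynyl endo | C=C[C@]1(C)[C@@H]2O[C@](OCC)(C#C)O[C@@H]2[C@H](I)[C@H]3OC(=O)C[C@@H]13 | intermediate
18 | bridged ortho ester: C7α–C11 bond, C11=CH2, C12(OEt) bonded to O8 and O9, 6β,3-lactone | C=C[C@]1(C)[C@@H]2O[C@@]3(OCC)O[C@@H]2[C@H](C3=C)[C@H]4OC(=O)C[C@@H]14 | intermediate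
19 | hydroxy Weinreb amide: 6β-OH, C5β-CH2C(=O)N(OMe)Me, ortho ester as in 18 | C=C[C@]1(C)[C@@H]2O[C@@]3(OCC)O[C@@H]2[C@H](C3=C)[C@@H](O)[C@H]1CC(=O)N(C)OC | intermediate
20 | angelic acid, (2Z)-2-methylbut-2-enoic acid | C/C=C(/C)C(=O)O | starting material
21 | 6β-angelate of 19 | C=C[C@]1(C)[C@@H]2O[C@@]3(OCC)O[C@@H]2[C@H](C3=C)[C@@H](OC(=O)/C(C)=C\C)[C@H]1CC(=O)N(C)OC | intermediate
22 | aldehyde: C5β-CH2CHO, 6β-angelate, ortho ester as in 18 | C=C[C@]1(C)[C@@H]2O[C@@]3(OCC)O[C@@H]2[C@H](C3=C)[C@@H](OC(=O)/C(C)=C\C)[C@H]1CC=O | intermediate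
23 | Mannich base: C5β-CH(CH2NMe2)CHO (mixture at the new centre) | C=C[C@]1(C)[C@@H]2O[C@@]3(OCC)O[C@@H]2[C@H](C3=C)[C@@H](OC(=O)/C(C)=C\C)[C@H]1C(CN(C)C)C=O | intermediate (not isolated)
24 | enal: C5β-C(=CH2)CHO, 6β-angelate, ortho ester as in 18 | C=C[C@]1(C)[C@@H]2O[C@@]3(OCC)O[C@@H]2[C@H](C3=C)[C@@H](OC(=O)/C(C)=C\C)[C@H]1C(=C)C=O | intermediate
25 | (5R,6S,7R,8R,9S,10S)-6-angeloyloxy-9-hydroxy-3-oxoelema-1,4(15),11(13)-trien-12,8-olide | C=C[C@]1(C)[C@H](O)[C@@H]2OC(=O)C(=C)[C@@H]2[C@@H](OC(=O)/C(C)=C\C)[C@H]1C(=C)C=O | intermediate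
26 | CNP0113462.5, (1S,5R,6S,7R,8R,9S,10S)-6-angeloyloxy-1,2-epoxy-9-hydroxy-3-oxoelema-4(15),11(13)-dien-12,8-olide | C=C1C(=O)O[C@@H]2[C@H]1[C@@H](OC(=O)/C(C)=C\C)[C@@H](C(=C)C=O)[C@](C)([C@H]1CO1)[C@@H]2O | target

**Totals**
Total steps: 17. Longest linear sequence: 16 steps (steps 2–17 from 3; equally steps 1 and 3–17 from 1).

**Three steps most likely to fail, with fallbacks**

Step 3 (a trisubstituted enal may react slowly or with poor face or endo control). The fallback sets out from 1 and 5 and returns at 8; it replaces catalyst control by a covalent auxiliary on the diene. The potassium dienolate of 1 (KOtBu, THF, −78 °C) is O-acylated with (S)-2-methoxy-2-phenylacetyl chloride to give (1E)-buta-1,3-dien-1-yl (2S)-2-methoxy-2-phenylacetate F1. Its BF3·OEt2-promoted Diels–Alder reaction with 5 (CH2Cl2, −78 °C; the phenyl ring stacks over one diene face) gives the O9 mandelate analogue of 6 F2. Wittig methylenation (Ph3PCH3Br, KN(SiMe3)2) gives the O9 mandelate analogue of 7 F3. K2CO3 in MeOH removes the auxiliary to give the C3 mono-silyl ether of 8 F4, and Bu4NF then gives 8.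

Step 11 (the bridged ring may close too slowly, or the C7 radical may be reduced or attack the C10 vinyl group). The fallback sets out from 15 and returns at 25; it uses an unstrained one-oxygen tether and adds the lactone carbonyl by oxidation.
- The diol of 15 is alkylated at the less hindered O8 through its stannylene acetal (Bu2SnO, toluene, reflux; propargyl bromide, Bu4NI) to give the O8 propargyl ether of 15 F5.
- Radical 5-exo-dig cyclization (Bu3SnH, AIBN, benzene, 80 °C) gives the 3-methylenetetrahydrofuran with free 9α-OH and intact 6β,3-lactone F6.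
- Et3SiOTf and 2,6-lutidine give the O9 triethylsilyl ether of F6 F7.
- The operations of steps 12–15 follow: Weinreb opening gives the hydroxy Weinreb amide from F7 F8; angeloylation gives the 6β-angelate of F8 F9; iBu2AlH gives the C3 aldehyde from F9 F10; aqueous formaldehyde with catalytic pyrrolidine and propionic acid gives the enal from F10 F11.
- Allylic oxidation of the cyclic allyl ether (CrO3, 3,5-dimethylpyrazole, CH2Cl2, −20 °C) gives the O9 triethylsilyl ether of 25 F12, and HF·pyridine gives 25.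

Step 17 (the C1 configuration depends on the ring conformer in the directed transition state). The fallback sets out from 25 and returns at 26; it replaces substrate direction by catalyst-controlled resolution. Undirected epoxidation of 25 with dimethyldioxirane (acetone, 0 °C) gives 26 together with the C1 epimer of 26 F13. Hydrolytic kinetic resolution with (S,S)-[N,N'-bis(3,5-di-tert-butylsalicylidene)cyclohexane-1,2-diaminato]cobalt acetate and 0.55 equiv H2O hydrolyses F13 to the (1R)-1,2-diol from F13 F14 and leaves 26, which is separated by chromatography.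

**Further compounds**
F1 | step 3 | (1E)-buta-1,3-dien-1-yl (2S)-2-methoxy-2-phenylacetate | C=C/C=C/OC(=O)[C@@H](OC)c1ccccc1
F2 | step 3 | O9 mandelate analogue of 6 | O=C[C@]1(C)[C@H](OC(=O)[C@@H](OC)c2ccccc2)C=CC[C@H]1CCO[Si](C)(C)C(C)(C)C
F3 | step 3 | O9 mandelate analogue of 7 | C=C[C@]1(C)[C@H](OC(=O)[C@@H](OC)c2ccccc2)C=CC[C@H]1CCO[Si](C)(C)C(C)(C)C
F4 | step 3 | C3 mono-silyl ether of 8 | C=C[C@]1(C)[C@H](O)C=CC[C@H]1CCO[Si](C)(C)C(C)(C)C
F5 | step 11 | O8 propargyl ether of 15 | C=C[C@]1(C)[C@H](O)[C@H](OCC#C)[C@H](I)[C@H]2OC(=O)C[C@@H]12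
F6 | step 11 | 3-methylenetetrahydrofuran with free 9α-OH and intact 6β,3-lactone | C=C[C@]1(C)[C@H](O)[C@@H]2OCC(=C)[C@@H]2[C@H]3OC(=O)C[C@@H]13
F7 | step 11 | O9 triethylsilyl ether of F6 | C=C[C@]1(C)[C@H](O[Si](CC)(CC)CC)[C@@H]2OCC(=C)[C@@H]2[C@H]3OC(=O)C[C@@H]13
F8 | step 11 | hydroxy Weinreb amide from F7 | C=C[C@]1(C)[C@H](O[Si](CC)(CC)CC)[C@@H]2OCC(=C)[C@@H]2[C@@H](O)[C@H]1CC(=O)N(C)OC
F9 | step 11 | 6β-angelate of F8 | C=C[C@]1(C)[C@H](O[Si](CC)(CC)CC)[C@@H]2OCC(=C)[C@@H]2[C@@H](OC(=O)/C(C)=C\C)[C@H]1CC(=O)N(C)OC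
F10 | step 11 | C3 aldehyde from F9 | C=C[C@]1(C)[C@H](O[Si](CC)(CC)CC)[C@@H]2OCC(=C)[C@@H]2[C@@H](OC(=O)/C(C)=C\C)[C@H]1CC=O
F11 | step 11 | enal from F10 | C=C[C@]1(C)[C@H](O[Si](CC)(CC)CC)[C@@H]2OCC(=C)[C@@H]2[C@@H](OC(=O)/C(C)=C\C)[C@H]1C(=C)C=O
F12 | step 11 | O9 triethylsilyl ether of 25 | C=C[C@]1(C)[C@H](O[Si](CC)(CC)CC)[C@@H]2OC(=O)C(=C)[C@@H]2[C@@H](OC(=O)/C(C)=C\C)[C@H]1C(=C)C=O
F13 | step 17 | C1 epimer of 26 | C=C1C(=O)O[C@@H]2[C@H]1[C@@H](OC(=O)/C(C)=C\C)[C@@H](C(=C)C=O)[C@](C)([C@@H]1CO1)[C@@H]2O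
F14 | step 17 | (1R)-1,2-diol from F13 | C=C1C(=O)O[C@@H]2[C@H]1[C@@H](OC(=O)/C(C)=C\C)[C@@H](C(=C)C=O)[C@](C)([C@@H](O)CO)[C@@H]2O
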